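**Strategy.** In germacrane numbering (C1 hemiketal carbon, C4 methyl-bearing ether carbon, C6 enol-lactone carbon) the ten-membered carbocycle C1–C10 holds a masked C1 ketone 1,5 to the C5=C6 enol-lactone double bond: an oxy-Cope retron. The route builds a p-menthane-like cyclohexane (C1, C6–C10) fused to the butenolide, with a vinyl carbinol at C1 and a cis (Z)-2-borylpropenyl group at C6. Its anionic oxy-Cope rearrangement forms C3–C4, expands the six-membered ring to the ten-membered one, unveils the C1 ketone and the C5=C6 ylidene lactone and sets C4 by chirality transfer. Boron-to-oxygen exchange, alkene isomerisation and hemiketalisation then close the 1,4-oxygen bridge.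

Key step: step 12

Remark: compounds 1, 4, 27 and 28 are taken as commercial; bicyclic intermediates carry 1-benzofuran locants and macrocycles germacrane locants; TBS = tert-butyldimethylsilyl, TIPS = triisopropylsilyl, TMS = trimethylsilyl, Bpin = 4,4,5,5-tetramethyl-1,3,2-dioxaborolan-2-yl.

Step 1
Reactants: 1 furan-3,4-diyldimethanol
Product: 2 [4-(TBS-oxymethyl)furan-3-yl]methanol
Conditions: NaH (1.0 equiv), THF, 0 °C; TBSCl (1.0 equiv), 0 → 25 °C
Reagents that add atoms: tert-butyl(chloro)dimethylsilane, CC(C)(C)[Si](C)(C)Cl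
Why: O-silylation of the monosodium alkoxide of a symmetric diol (statistical monoprotection, favoured by one equivalent of NaH); no stereocentre.

Step 2
Reactants: 2 [4-(TBS-oxymethyl)furan-3-yl]methanol
Product: 3 4-(TBS-oxymethyl)furan-3-carboxylic acid
Conditions: TEMPO (2,2,6,6-tetramethylpiperidin-1-oxyl, 20 mol %), PhI(OAc)2 (2.2 equiv), MeCN/H2O, 25 °C
Reagents that add atoms: water, O
Why: Oxoammonium (TEMPO/PhI(OAc)2) oxidation of the primary furylmethanol through the aldehyde hydrate to the acid, which should leave the furan and the silyl ether untouched; no stereocentre.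

Step 3
Reactants: 3 4-(TBS-oxymethyl)furan-3-carboxylic acid; 4 methyl (2S)-3-bromo-2-methylpropanoate
Product: 7 methyl (2R)-4-[4-(TBS-oxymethyl)furan-3-yl]-2-methyl-4-oxobutanoate, via acid chloride 5 (not isolated), via alkylzinc bromide 6 (not isolated)
Conditions: 3, Me2C=C(Cl)NMe2, CH2Cl2, 0 °C; 4, Zn dust, LiCl, THF, 25 °C; then combine, Pd(PPh3)4 (5 mol %), THF, 0 → 25 °C
Reagents that add atoms: none
Why: Negishi acylation of an acid chloride with an ester-chelated zinc homoenolate, which is configurationally stable at its α-carbon, so the methyl-bearing centre (later C10) comes unchanged from the chiral pool.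

Step 4
Reactants: 7 methyl (2R)-4-[4-(TBS-oxymethyl)furan-3-yl]-2-methyl-4-oxobutanoate
Product: 9 (3R,5S)-5-[4-(TBS-oxymethyl)furan-3-yl]-3-methyloxolan-2-one (trans lactone), via hydroxy ester 8 (not isolated)
Conditions: (R)-2-methyl-CBS-oxazaborolidine (C18H20BNO, 10 mol %), BH3·SMe2, THF, −20 °C; MeOH quench; then PPTS (cat.), toluene, 50 °C
Reagents that add atoms: none
Why: Corey–Bakshi–Shibata reduction, the (R)-oxazaborolidine differentiating furyl (large) from methylene (small) to set the 4S carbinol (later C8) under reagent control, followed by acid-catalysed lactonisation to the trans lactone.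

Step 5
Reactants: 9 (3R,5S)-5-[4-(TBS-oxymethyl)furan-3-yl]-3-methyloxolan-2-one
Product: 12 (2R,4S)-4-[4-(TBS-oxymethyl)furan-3-yl]-2-methyl-4-(TIPS-oxy)butanoic acid, via potassium hydroxy carboxylate 10 (not isolated), via bis-silylated ester 11 (not isolated)
Conditions: KOH, MeOH/H2O, 25 °C, concentrate; TIPSOTf (2.5 equiv), 2,6-lutidine, CH2Cl2, 0 → 25 °C; then K2CO3 (cat.), MeOH/H2O, 25 °C
Reagents that add atoms: potassium hydroxide, [K+].[OH-]; triisopropylsilyl trifluoromethanesulfonate, CC(C)[Si](C(C)C)(C(C)C)OS(=O)(=O)C(F)(F)F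
Why: Lactone saponification, exhaustive O-silylation and selective methanolysis of the labile silyl ester (protecting-group chemistry) leave both stereocentres untouched; the bulky TIPS ether is chosen to suppress silyloxy participation in the next step.

Step 6
Reactants: 12 (2R,4S)-4-[4-(TBS-oxymethyl)furan-3-yl]-2-methyl-4-(TIPS-oxy)butanoic acid
Product: 14 (4S,6R)-3-(TBS-oxymethyl)-6-methyl-4-(TIPS-oxy)-5,6-dihydro-1-benzofuran-7(4H)-one, via acid chloride 13 (not isolated)
Conditions: Me2C=C(Cl)NMe2, CH2Cl2, 0 °C; then SnCl4, CH2Cl2, −78 °C, high dilution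
Reagents that add atoms: none
Why: Intramolecular Friedel–Crafts acylation of the free furan α-position next to the tether (six-membered ring closure) by an acid chloride made under neutral conditions; no new stereocentre, and the low temperature should protect the α-methyl centre from enolisation.

Step 7
Reactants: 14 (4S,6R)-3-(TBS-oxymethyl)-6-methyl-4-(TIPS-oxy)-5,6-dihydro-1-benzofuran-7(4H)-one
Product: 15 (4S,6R,7R)-7-ethenyl-3-(TBS-oxymethyl)-6-methyl-4-(TIPS-oxy)-4,5,6,7-tetrahydro-1-benzofuran-7-ol (vinyl trans to the 6-methyl group)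
Conditions: CH2=CHMgBr, CeCl3, THF, −78 °C
Reagents that add atoms: vinylmagnesium bromide, C=C[Mg]Br
Why: Organocerium-type 1,2-addition to the 2-furyl ketone; C7 (germacrane C1) is set by substrate control, vinyl entering trans to the adjacent pseudo-equatorial methyl group (equatorial attack, the usual course for α-methylcyclohexanones), so the hydroxyl is cis to the methyl.

Step 8
Reactants: 15 (4S,6R,7R)-7-ethenyl-3-(TBS-oxymethyl)-6-methyl-4-(TIPS-oxy)-4,5,6,7-tetrahydro-1-benzofuran-7-ol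
Product: 16 (4S,6R,7R)-7-ethenyl-3-(TBS-oxymethyl)-6-methyl-4-(TIPS-oxy)-7-(TMS-oxy)-4,5,6,7-tetrahydro-1-benzofuran
Conditions: 1-(trimethylsilyl)imidazole, CH2Cl2, 25 °C
Reagents that add atoms: 1-(trimethylsilyl)imidazole, C[Si](C)(C)n1ccnc1
Why: Non-acidic silylation of the hindered tertiary alcohol avoids ionisation of the furfuryl-allylic carbinol and gives a non-chelating neighbour for step 10; no stereochemical change.

Step 9
Reactants: 16 (4S,6R,7R)-7-ethenyl-3-(TBS-oxymethyl)-6-methyl-4-(TIPS-oxy)-7-(TMS-oxy)-4,5,6,7-tetrahydro-1-benzofuran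
Product: 18 (4S,6R,7R)-7-ethenyl-7a-hydroxy-3-(TBS-oxymethyl)-6-methyl-4-(TIPS-oxy)-7-(TMS-oxy)-5,6,7,7a-tetrahydro-1-benzofuran-2(4H)-one (pseudo-acid, 7a epimers), via furan endoperoxide 17 (not isolated)
Conditions: O2, rose bengal (C20H2Cl4I4Na2O5, cat.), visible light, iPr2NEt, CH2Cl2, −78 °C
Reagents that add atoms: oxygen, O=O
Why: [4+2] cycloaddition of singlet oxygen to the furan and base-induced Kornblum–DeLaMare fragmentation of the endoperoxide, whose only C–H (C2) is removed, so the carbonyl forms at C2 and the hemiketal at C7a (an equilibrating pseudo-acid centre).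

Step 10
Reactants: 18 (4S,6R,7R)-7-ethenyl-7a-hydroxy-3-(TBS-oxymethyl)-6-methyl-4-(TIPS-oxy)-7-(TMS-oxy)-5,6,7,7a-tetrahydro-1-benzofuran-2(4H)-one
Product: 19 (4S,6R,7R,7aS)-7-ethenyl-3-(TBS-oxymethyl)-6-methyl-7a-(prop-1-yn-1-yl)-4-(TIPS-oxy)-7-(TMS-oxy)-5,6,7,7a-tetrahydro-1-benzofuran-2(4H)-one
Conditions: CH3C≡CMgBr (3 equiv), CeCl3, THF, −78 → 0 °C; aq. NH4Cl, pH 4–5 work-up
Reagents that add atoms: prop-1-yn-1-ylmagnesium bromide, CC#C[Mg]Br
Why: Grignard addition to the ring-opened keto-carboxylate form of the pseudo-acid and relactonisation; C7a (germacrane C6) is set by polar Felkin–Anh control, the small alkynyl nucleophile attacking axially anti to the neighbouring axial C7–OSiMe3 bond, which places the alkyne cis to the vinyl group.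

Step 11
Reactants: 19 (4S,6R,7R,7aS)-7-ethenyl-3-(TBS-oxymethyl)-6-methyl-7a-(prop-1-yn-1-yl)-4-(TIPS-oxy)-7-(TMS-oxy)-5,6,7,7a-tetrahydro-1-benzofuran-2(4H)-one
Product: 21 (4S,6R,7R,7aS)-7-ethenyl-7-hydroxy-3-(TBS-oxymethyl)-6-methyl-7a-[(1Z)-2-Bpin-prop-1-en-1-yl]-4-(TIPS-oxy)-5,6,7,7a-tetrahydro-1-benzofuran-2(4H)-one, via silyl ether boronate 20 (not isolated)
Conditions: pinacolborane, Cp2Zr(H)Cl (10 mol %), Et3N (10 mol %), THF, 60 °C; then MeOH, K2CO3, 0 °C
Reagents that add atoms: pinacolborane, [H]B1OC(C)(C)C(C)(C)O1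
Why: Cp2Zr(H)Cl-catalysed syn-hydroboration of the internal alkyne puts boron on the less hindered methyl-bearing carbon (Z alkenylboronate, boron trans to the ring) ahead of the hindered vinyl group, and carbonate methanolysis then removes only the labile tertiary TMS ether.

Step 12
Reactants: 21 (4S,6R,7R,7aS)-7-ethenyl-7-hydroxy-3-(TBS-oxymethyl)-6-methyl-7a-[(1Z)-2-Bpin-prop-1-en-1-yl]-4-(TIPS-oxy)-5,6,7,7a-tetrahydro-1-benzofuran-2(4H)-one
Product: 23 (4S,5Z,8S,10R)-4-hydroxy-13-(TBS-oxy)-1-oxo-8-(TIPS-oxy)germacra-5,7(11)-dien-12,6-olide, via potassium enolate 22 (not isolated)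
Conditions: KN(SiMe3)2 (1.05 equiv), 18-crown-6, THF, −78 → 0 °C; then NaBO3·4H2O, NaHCO3, THF/H2O, 0 → 25 °C
Reagents that add atoms: sodium perborate tetrahydrate (NaBO3·4H2O), O.O.O.O.[Na+].[O-]B1OO1
Why: KN(SiMe3)2 gives the potassium alkoxide at C1, which undergoes an anionic oxy-Cope [3,3] sigmatropic shift, the reaction type of divinylcyclohexanol-to-cyclodecenone ring expansions: C1–C6 breaks as C3–C4 forms, and the departing C4–C5–C6 unit is stabilised as a butenolide dienolate with a boron-bearing terminus. The ten-membered carbocycle closes by four-carbon ring expansion of the cyclohexane through a six-membered chair transition state (a pericyclic closure, not an exo or endo ring closure). The planar fused butenolide keeps the alkenyl group axial and the cis vinyl group equatorial and anti to C7, so a single chair is available; it leads to the (5Z) enol lactone and to bond formation on one face of C4. C4 is therefore set by chirality transfer from C6 (7aS) through that chair together with the Z geometry of the alkenylboronate (methyl inside, boron outside), and the buffered perborate oxidation then replaces boron by hydroxyl with retention. The step needs the concerted [3,3] path to beat heterolytic fragmentation with [1,3] recombination and acyl transfer onto the lactone, which the doubly oxygenated, allylic C1–C6 bond and the conjugation gained in the product should secure at or below 0 °C; the oxidant is added to the cold enolate so that the allylic boronate is oxidised before it can add to the liberated ketone.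

Step 13
Reactants: 23 (4S,5Z,8S,10R)-4-hydroxy-13-(TBS-oxy)-1-oxo-8-(TIPS-oxy)germacra-5,7(11)-dien-12,6-olide
Product: 24 (1R,4S,5E,8S,10R)-1,4-epoxy-1-hydroxy-13-(TBS-oxy)-8-(TIPS-oxy)germacra-5,7(11)-dien-12,6-olide
Conditions: I2 (5 mol %), CH2Cl2, visible light, 25 °C
Reagents that add atoms: none
Why: Iodine-atom-catalysed E/Z equilibration of the γ-ylidene butenolide (reversible addition at C5) under thermodynamic control: only the 5E (ring-cis) isomer can close the transannular C1/C4 hemiketal, which should drain the equilibrium, and C1 is fixed by the necessarily cis bridge to C4.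

Step 14
Reactants: 24 (1R,4S,5E,8S,10R)-1,4-epoxy-1-hydroxy-13-(TBS-oxy)-8-(TIPS-oxy)germacra-5,7(11)-dien-12,6-olide
Product: 25 (1R,4S,5E,8S,10R)-1,4-epoxy-1,8,13-trihydroxygermacra-5,7(11)-dien-12,6-olide
Conditions: HF·pyridine, pyridine, THF, 0 → 25 °C
Reagents that add atoms: none
Why: Fluoride-mediated desilylation of the primary TBS and secondary TIPS ethers under buffered conditions that the ylidene lactone and the bridged hemiketal should tolerate; no stereochemical change.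

Step 15
Reactants: 25 (1R,4S,5E,8S,10R)-1,4-epoxy-1,8,13-trihydroxygermacra-5,7(11)-dien-12,6-olide
Product: 26 (1R,4S,5E,8S,10R)-13-acetoxy-1,4-epoxy-1,8-dihydroxygermacra-5,7(11)-dien-12,6-olide
Conditions: AcCl (1.05 equiv), 2,4,6-collidine, CH2Cl2, −78 °C
Reagents that add atoms: acetyl chloride, CC(=O)Cl
Why: Kinetically selective acylation of the primary allylic alcohol, the secondary C8 hydroxyl and the tertiary hemiketal hydroxyl reacting far more slowly with acetyl chloride and a hindered base at low temperature.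

Step 16
Reactants: 27 (tert-butyldimethylsilyloxy)acetaldehyde; 28 ethyl 2-(triphenylphosphoranylidene)propanoate
Product: 29 ethyl (2E)-4-(TBS-oxy)-2-methylbut-2-enoate
Conditions: CH2Cl2, 25 °C
Reagents that add atoms: none
Why: Wittig olefination with a stabilised α-methyl ylide, which should give the E trisubstituted enoate.

Step 17
Reactants: 29 ethyl (2E)-4-(TBS-oxy)-2-methylbut-2-enoate
Product: 30 (2E)-4-(TBS-oxy)-2-methylbut-2-enoic acid
Conditions: LiOH, THF/H2O, 0 → 25 °C; then 1 M HCl to pH 4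
Reagents that add atoms: lithium hydroxide, [Li+].[OH-]
Why: Ester saponification that leaves the primary silyl ether and the alkene geometry intact.

Step 18
Reactants: 26 (1R,4S,5E,8S,10R)-13-acetoxy-1,4-epoxy-1,8-dihydroxygermacra-5,7(11)-dien-12,6-olide; 30 (2E)-4-(TBS-oxy)-2-methylbut-2-enoic acid
Product: 32 (1R,4S,5E,8S,10R)-13-acetoxy-1,4-epoxy-1-hydroxy-8-[(2E)-4-(TBS-oxy)-2-methylbut-2-enoyloxy]germacra-5,7(11)-dien-12,6-olide, via mixed anhydride 31 (not isolated)
Conditions: 30, 2,4,6-trichlorobenzoyl chloride, Et3N, THF, 25 °C; then 26, DMAP, toluene, 25 °C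
Reagents that add atoms: none
Why: Yamaguchi esterification acylates the secondary allylic C8 hydroxyl with retention, the tertiary bridgehead hemiketal hydroxyl being too hindered to compete.

Step 19
Reactants: 32 (1R,4S,5E,8S,10R)-13-acetoxy-1,4-epoxy-1-hydroxy-8-[(2E)-4-(TBS-oxy)-2-methylbut-2-enoyloxy]germacra-5,7(11)-dien-12,6-olide
Product: 33 CNP0154520.2, (1R,4S,5E,8S,10R)-13-acetoxy-1,4-epoxy-1-hydroxy-8-[(2E)-4-hydroxy-2-methylbut-2-enoyloxy]germacra-5,7(11)-dien-12,6-olide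
Conditions: HF·pyridine, pyridine, THF, 0 °C
Reagents that add atoms: none
Why: Fluoride desilylation of the primary TBS ether under buffered conditions that should spare the acetate, both unsaturated esters and the hemiketal.

**Compound list**

1 | furan-3,4-diyldimethanol | OCc1cocc1CO | starting material
2 | [4-(TBS-oxymethyl)furan-3-yl]methanol | OCc1cocc1CO[Si](C)(C)C(C)(C)C | intermediate
3 | 4-(TBS-oxymethyl)furan-3-carboxylic acid | OC(=O)c1cocc1CO[Si](C)(C)C(C)(C)C | intermediate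
4 | methyl (2S)-3-bromo-2-methylpropanoate | C[C@H](CBr)C(=O)OC | starting material
5 | 4-(TBS-oxymethyl)furan-3-carbonyl chloride | ClC(=O)c1cocc1CO[Si](C)(C)C(C)(C)C | intermediate
6 | [(2S)-3-methoxy-2-methyl-3-oxopropyl]zinc bromide | C[C@H](C[Zn]Br)C(=O)OC | intermediate
7 | methyl (2R)-4-[4-(TBS-oxymethyl)furan-3-yl]-2-methyl-4-oxobutanoate | C[C@H](CC(=O)c1cocc1CO[Si](C)(C)C(C)(C)C)C(=O)OC | intermediate
8 | methyl (2R,4S)-4-[4-(TBS-oxymethyl)furan-3-yl]-4-hydroxy-2-methylbutanoate | C[C@H](C[C@H](O)c1cocc1CO[Si](C)(C)C(C)(C)C)C(=O)OC | intermediate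
9 | (3R,5S)-5-[4-(TBS-oxymethyl)furan-3-yl]-3-methyloxolan-2-one | C[C@@H]1C[C@@H](c2cocc2CO[Si](C)(C)C(C)(C)C)OC1=O | intermediate
10 | potassium (2R,4S)-4-[4-(TBS-oxymethyl)furan-3-yl]-4-hydroxy-2-methylbutanoate | C[C@H](C[C@H](O)c1cocc1CO[Si](C)(C)C(C)(C)C)C(=O)[O-].[K+] | intermediate
11 | triisopropylsilyl (2R,4S)-4-[4-(TBS-oxymethyl)furan-3-yl]-2-methyl-4-(TIPS-oxy)butanoate | C[C@H](C[C@H](O[Si](C(C)C)(C(C)C)C(C)C)c1cocc1CO[Si](C)(C)C(C)(C)C)C(=O)O[Si](C(C)C)(C(C)C)C(C)C | intermediate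
12 | (2R,4S)-4-[4-(TBS-oxymethyl)furan-3-yl]-2-methyl-4-(TIPS-oxy)butanoic acid | C[C@H](C[C@H](O[Si](C(C)C)(C(C)C)C(C)C)c1cocc1CO[Si](C)(C)C(C)(C)C)C(=O)O | intermediate
13 | (2R,4S)-4-[4-(TBS-oxymethyl)furan-3-yl]-2-methyl-4-(TIPS-oxy)butanoyl chloride | C[C@H](C[C@H](O[Si](C(C)C)(C(C)C)C(C)C)c1cocc1CO[Si](C)(C)C(C)(C)C)C(=O)Cl | intermediate
14 | (4S,6R)-3-(TBS-oxymethyl)-6-methyl-4-(TIPS-oxy)-5,6-dihydro-1-benzofuran-7(4H)-one | C[C@@H]1C[C@H](O[Si](C(C)C)(C(C)C)C(C)C)c2c(CO[Si](C)(C)C(C)(C)C)coc2C1=O | intermediate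
15 | (4S,6R,7R)-7-ethenyl-3-(TBS-oxymethyl)-6-methyl-4-(TIPS-oxy)-4,5,6,7-tetrahydro-1-benzofuran-7-ol | C[C@@H]1C[C@H](O[Si](C(C)C)(C(C)C)C(C)C)c2c(CO[Si](C)(C)C(C)(C)C)coc2[C@@]1(O)C=C | intermediate
16 | (4S,6R,7R)-7-ethenyl-3-(TBS-oxymethyl)-6-methyl-4-(TIPS-oxy)-7-(TMS-oxy)-4,5,6,7-tetrahydro-1-benzofuran | C[C@@H]1C[C@H](O[Si](C(C)C)(C(C)C)C(C)C)c2c(CO[Si](C)(C)C(C)(C)C)coc2[C@@]1(O[Si](C)(C)C)C=C | intermediate
17 | 2,7a-epidioxy-2,7a-dihydro derivative of 16 (furan endoperoxide, either face) | C[C@@H]1C[C@H](O[Si](C(C)C)(C(C)C)C(C)C)C2=C(CO[Si](C)(C)C(C)(C)C)C3OOC2(O3)[C@@]1(O[Si](C)(C)C)C=C | intermediate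
18 | (4S,6R,7R)-7-ethenyl-7a-hydroxy-3-(TBS-oxymethyl)-6-methyl-4-(TIPS-oxy)-7-(TMS-oxy)-5,6,7,7a-tetrahydro-1-benzofuran-2(4H)-one | C[C@@H]1C[C@H](O[Si](C(C)C)(C(C)C)C(C)C)C2=C(CO[Si](C)(C)C(C)(C)C)C(=O)OC2(O)[C@@]1(O[Si](C)(C)C)C=C | intermediate
19 | (4S,6R,7R,7aS)-7-ethenyl-3-(TBS-oxymethyl)-6-methyl-7a-(prop-1-yn-1-yl)-4-(TIPS-oxy)-7-(TMS-oxy)-5,6,7,7a-tetrahydro-1-benzofuran-2(4H)-one | C[C@@H]1C[C@H](O[Si](C(C)C)(C(C)C)C(C)C)C2=C(CO[Si](C)(C)C(C)(C)C)C(=O)O[C@]2(C#CC)[C@@]1(O[Si](C)(C)C)C=C | intermediate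
20 | (4S,6R,7R,7aS)-7-ethenyl-3-(TBS-oxymethyl)-6-methyl-7a-[(1Z)-2-Bpin-prop-1-en-1-yl]-4-(TIPS-oxy)-7-(TMS-oxy)-5,6,7,7a-tetrahydro-1-benzofuran-2(4H)-one | C[C@@H]1C[C@H](O[Si](C(C)C)(C(C)C)C(C)C)C2=C(CO[Si](C)(C)C(C)(C)C)C(=O)O[C@]2(/C=C(\C)B3OC(C)(C)C(C)(C)O3)[C@@]1(O[Si](C)(C)C)C=C | intermediate
21 | (4S,6R,7R,7aS)-7-ethenyl-7-hydroxy-3-(TBS-oxymethyl)-6-methyl-7a-[(1Z)-2-Bpin-prop-1-en-1-yl]-4-(TIPS-oxy)-5,6,7,7a-tetrahydro-1-benzofuran-2(4H)-one | C[C@@H]1C[C@H](O[Si](C(C)C)(C(C)C)C(C)C)C2=C(CO[Si](C)(C)C(C)(C)C)C(=O)O[C@]2(/C=C(\C)B3OC(C)(C)C(C)(C)O3)[C@@]1(O)C=C | intermediate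
22 | potassium (1E)-enolate of (4R,5Z,8S,10R)-4-Bpin-13-(TBS-oxy)-1-oxo-8-(TIPS-oxy)germacra-5,7(11)-dien-12,6-olide | C[C@@H]1C[C@H](O[Si](C(C)C)(C(C)C)C(C)C)C2=C(CO[Si](C)(C)C(C)(C)C)C(=O)O\C2=C/[C@@](C)(B3OC(C)(C)C(C)(C)O3)C/C=C1/[O-].[K+] | intermediate
23 | (4S,5Z,8S,10R)-4-hydroxy-13-(TBS-oxy)-1-oxo-8-(TIPS-oxy)germacra-5,7(11)-dien-12,6-olide | C[C@@H]1C[C@H](O[Si](C(C)C)(C(C)C)C(C)C)C2=C(CO[Si](C)(C)C(C)(C)C)C(=O)O\C2=C/[C@@](C)(O)CCC1=O | intermediate
24 | (1R,4S,5E,8S,10R)-1,4-epoxy-1-hydroxy-13-(TBS-oxy)-8-(TIPS-oxy)germacra-5,7(11)-dien-12,6-olide | CC(C)(C)[Si](C)(C)OCC1=C2/C(=C\[C@]3(C)CC[C@@](O)(O3)[C@H](C)C[C@@H]2O[Si](C(C)C)(C(C)C)C(C)C)OC1=O | intermediate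
25 | (1R,4S,5E,8S,10R)-1,4-epoxy-1,8,13-trihydroxygermacra-5,7(11)-dien-12,6-olide | OCC1=C2/C(=C\[C@]3(C)CC[C@@](O)(O3)[C@H](C)C[C@@H]2O)OC1=O | intermediate
26 | (1R,4S,5E,8S,10R)-13-acetoxy-1,4-epoxy-1,8-dihydroxygermacra-5,7(11)-dien-12,6-olide | CC(=O)OCC1=C2/C(=C\[C@]3(C)CC[C@@](O)(O3)[C@H](C)C[C@@H]2O)OC1=O | intermediate
27 | (tert-butyldimethylsilyloxy)acetaldehyde | O=CCO[Si](C)(C)C(C)(C)C | starting material
28 | ethyl 2-(triphenylphosphoranylidene)propanoate | CCOC(=O)C(C)=P(c1ccccc1)(c1ccccc1)c1ccccc1 | starting material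
29 | ethyl (2E)-4-(TBS-oxy)-2-methylbut-2-enoate | CCOC(=O)/C(C)=C/CO[Si](C)(C)C(C)(C)C | intermediate
30 | (2E)-4-(TBS-oxy)-2-methylbut-2-enoic acid | OC(=O)/C(C)=C/CO[Si](C)(C)C(C)(C)C | intermediate
31 | (2E)-4-(TBS-oxy)-2-methylbut-2-enoic 2,4,6-trichlorobenzoic anhydride | O=C(OC(=O)c1c(Cl)cc(Cl)cc1Cl)/C(C)=C/CO[Si](C)(C)C(C)(C)C | intermediate
32 | (1R,4S,5E,8S,10R)-13-acetoxy-1,4-epoxy-1-hydroxy-8-[(2E)-4-(TBS-oxy)-2-methylbut-2-enoyloxy]germacra-5,7(11)-dien-12,6-olide | CC(=O)OCC1=C2/C(=C\[C@]3(C)CC[C@@](O)(O3)[C@H](C)C[C@@H]2OC(=O)/C(C)=C/CO[Si](C)(C)C(C)(C)C)OC1=O | intermediate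
33 | CNP0154520.2 | CC(=O)OCC1=C2/C(=C\[C@]3(C)CC[C@@](O)(O3)[C@H](C)C[C@@H]2OC(=O)/C(C)=C/CO)OC1=O | target

**Step count and risks**

Total step count: 19. Longest linear sequence: 17 steps (steps 1–15, 18 and 19).

Most likely to fail:

1. Step 12 (key step). The alkoxide may fragment heterolytically (retro-aldol-type C1–C6 cleavage) and recombine without concert or be protonated. It may instead transfer the lactone acyl group. After protonation the allylic boronate may add across the ring to the new ketone. The basic oxidation may epimerise the ketone α-centre (C10), and a non-chair transition state would erode the chirality transfer to C4. Fallback: leave the alkoxide manifold. The methanolysis in step 11 is omitted and the silyl ether 20 is isolated. Heating 20 in degassed toluene at 140–160 °C (sealed tube) should effect the neutral siloxy-Cope rearrangement through the same chair. This gives the ten-membered trimethylsilyl enol ether boronate F1, which has no free ketone and has never seen base. NaBO3·4H2O in buffered THF/water then oxidises the C–B bond with retention and hydrolyses the enol ether, returning to 23.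

2. Step 13. Iodine-atom addition to the hindered enol-ester double bond may be too slow for the equilibrium to reach the ring-cis isomer, or traces of HI may ionise the tertiary allylic alcohol. Fallback: set the geometry by elimination after the bridge exists. Aqueous trifluoroacetic acid in THF should hydrate 23 (protonation at C5, water capture at C6), and the now flexible ring closes the C1/C4 hemiketal. This gives the bridged γ-hydroxybutenolide (C5 methylene pseudo-acid) F2. Dehydration of the pseudo-acid (trifluoroacetic anhydride, pyridine, 0 °C) can then only form the ring-cis 5E ylidene lactone, returning to 24.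

3. Step 10. The hindered keto-carboxylate may add the alkynyl nucleophile sluggishly, or chelation may override the Felkin–Anh preference and give the wrong face at C7a, which would invert the later transfer to C4. Fallback: form the bond on the closed ring. Acetylation of 18 (Ac2O, DMAP, pyridine) gives the 7a-acetoxy butenolide (pseudo-acetate) F3. BF3·OEt2 and tributyl(prop-1-yn-1-yl)stannane in CH2Cl2 at −78 °C should ionise it to the planar acyl-oxocarbenium ion, which is alkynylated anti to the pseudo-axial 7-silyloxy group, returning to 19.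

**Further compounds**

F1 | step 12 | (1E,4R,5Z,8S,10R)-4-Bpin-13-(TBS-oxy)-8-(TIPS-oxy)-1-(TMS-oxy)germacra-1,5,7(11)-trien-12,6-olide | C[C@@H]1C[C@H](O[Si](C(C)C)(C(C)C)C(C)C)C2=C(CO[Si](C)(C)C(C)(C)C)C(=O)O\C2=C/[C@@](C)(B3OC(C)(C)C(C)(C)O3)C/C=C1/O[Si](C)(C)C
F2 | step 13 | (1R,4S,8S,10R)-1,4-epoxy-1,6-dihydroxy-13-(TBS-oxy)-8-(TIPS-oxy)germacr-7(11)-en-12,6-olide (C6 epimers) | CC(C)(C)[Si](C)(C)OCC1=C2C(O)(C[C@]3(C)CC[C@@](O)(O3)[C@H](C)C[C@@H]2O[Si](C(C)C)(C(C)C)C(C)C)OC1=O
F3 | step 10 | (4S,6R,7R)-7a-acetoxy-7-ethenyl-3-(TBS-oxymethyl)-6-methyl-4-(TIPS-oxy)-7-(TMS-oxy)-5,6,7,7a-tetrahydro-1-benzofuran-2(4H)-one (7a epimers) | C[C@@H]1C[C@H](O[Si](C(C)C)(C(C)C)C(C)C)C2=C(CO[Si](C)(C)C(C)(C)C)C(=O)OC2(OC(C)=O)[C@@]1(O[Si](C)(C)C)C=C
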